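**Retrosynthetic overview**

- Target ⇒ ring-closing metathesis of an acyclic nona-1,7-diene ester (ring bond C3=C4, propene lost). The cyclohexene is the only ring built and is closed in the last step; the coumarin bicycle is bought intact as umbelliferone.
- Diene ester ⇒ O-acylation of a homoallylic alcohol with (2R)-2-methylbutanoyl chloride (separate four-step Evans branch); the alcohol ⇒ Brown allylation of an α-quaternary aldehyde, which sets the carbinol centre.
- Aldehyde ⇒ iridium-catalysed olefin isomerisation–Claisen rearrangement of a methallyl ether: it makes the bond to the gem-dimethyl carbon and sets the CH–CH2OAr centre by 1,3-chirality transfer.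
- Claisen substrate ⇒ Mitsunobu etherification of umbelliferone with an E-allylic alcohol ⇒ Negishi methylalumination/hydroxymethylation of the methallyl ether of (R)-but-3-yn-2-ol.

Assumption: the SMILES is read as the (1R,5S)-ring, (2R)-acyl isomer (ring substituents cis); (R)-but-3-yn-2-ol, (R)-4-benzyl-1,3-oxazolidin-2-one, umbelliferone and B-allyldiisopinocampheylborane of the (−)-α-pinene series are bought.

**Route**

Step 1
Reactants: 1 (4R)-4-benzyl-1,3-oxazolidin-2-one; 2 butanoyl chloride
Product: 4 (4R)-4-benzyl-3-butanoyl-1,3-oxazolidin-2-one, via lithium oxazolidinide 3 (not isolated)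
Conditions: n-BuLi, THF, −78 °C; then 2, −78 → 0 °C
Reagents that add atoms: none
Why: N-acylation of the lithiated Evans auxiliary by the acid chloride, with no stereocentre touched.

Step 2
Reactants: 4
Product: 6 (4R)-4-benzyl-3-[(2R)-2-methylbutanoyl]-1,3-oxazolidin-2-one, via sodium Z-enolate 5 (not isolated)
Conditions: NaHMDS, THF, −78 °C; MeI, −78 °C
Reagents that add atoms: iodomethane, CI
Why: Evans asymmetric alkylation, in which the chelated Z-enolate is methylated on the face anti to the benzyl group and so gives the (2R) centre (dr about 10:1, minor isomer removed by chromatography).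

Step 3
Reactants: 6
Product: 8 (2R)-2-methylbutanoic acid, via lithium peroxycarboxylate 7 (not isolated)
Conditions: LiOH, 30% H2O2, THF–H2O 3:1, 0 °C; aq. Na2SO3; 1 M HCl to pH 2, Et2O extraction
Reagents that add atoms: hydrogen peroxide, OO
Why: Lithium hydroperoxide cleaves the exocyclic imide carbonyl selectively and without α-epimerisation, the auxiliary being recovered.

Step 4
Reactants: 8
Product: 9 (2R)-2-methylbutanoyl chloride
Conditions: (COCl)2, DMF (cat.), CH2Cl2, 0 °C → rt; volatiles removed, used as a CH2Cl2 solution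
Reagents that add atoms: oxalyl chloride, O=C(Cl)C(Cl)=O
Why: Base-free acid chloride formation (Vilsmeier-type activation) leaves the purely alkyl-substituted α-centre configurationally intact.

Step 5
Reactants: 10 (2R)-but-3-yn-2-ol; 11 3-chloro-2-methylprop-1-ene
Product: 13 (3R)-3-[(2-methylprop-2-en-1-yl)oxy]but-1-yne, via sodium alkoxide 12 (not isolated)
Conditions: NaH, Bu4NI (cat.), THF, 0 → 40 °C
Reagents that add atoms: none
Why: Williamson etherification at oxygen, so the carbinol C–O bond is not broken and the (R) centre is carried through.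

Step 6
Reactants: 13
Product: 16 (2E,4R)-3-methyl-4-[(2-methylprop-2-en-1-yl)oxy]pent-2-en-1-ol, via alkenyldimethylalane 14 (not isolated), via lithium alkenylaluminate 15 (not isolated)
Conditions: Me3Al, Cp2ZrCl2 (20 mol %), CH2Cl2, 0 °C → rt; volatiles off; n-BuLi (1 equiv), hexane–THF, −78 → 0 °C; (CH2O)n, rt; aq. Rochelle salt
Reagents that add atoms: trimethylaluminium, C[Al](C)C; paraformaldehyde (formaldehyde), C=O
Why: Negishi zirconium-catalysed syn-methylalumination puts CH3 on the internal and Al on the terminal alkyne carbon, and the aluminate adds to formaldehyde with retention, which fixes the E trisubstituted alkene.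

Step 7
Reactants: 16; 17 7-hydroxy-2H-chromen-2-one (umbelliferone)
Product: 18 7-{[(2E,4R)-3-methyl-4-[(2-methylprop-2-en-1-yl)oxy]pent-2-en-1-yl]oxy}-2H-chromen-2-one
Conditions: PPh3, DIAD, THF, 0 °C → rt
Reagents that add atoms: none
Why: Mitsunobu etherification of an unhindered primary allylic alcohol with the acidic phenol (pKa about 8) proceeds by direct SN2 displacement, the hindered γ-carbon disfavouring SN2′.

Step 8
Reactants: 18
Product: 20 (3S,4E)-2,2,4-trimethyl-3-{[(2-oxo-2H-chromen-7-yl)oxy]methyl}hex-4-enal, via isobutenyl ether 19 (not isolated)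
Conditions: [IrCl(C8H14)2]2 (1 mol %), PCy3 (6 mol %), NaBPh4 (2 mol %), CH2Cl2–acetone 25:1, rt; then PPh3 (6 mol %), toluene, 100 °C
Reagents that add atoms: none
Why: Olefin isomerisation–Claisen rearrangement, in which the cationic iridium catalyst moves only the terminal methallyl double bond into conjugation with oxygen and the resulting allyl vinyl ether rearranges suprafacially with the carbinol methyl equatorial, so the (4R) centre is transferred to the new (3S) centre together with the quaternary carbon and an E ethylidene group.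

Step 9
Reactants: 20
Product: 22 (4R,6S,7E)-5,5,7-trimethyl-6-{[(2-oxo-2H-chromen-7-yl)oxy]methyl}nona-1,7-dien-4-ol, via diisopinocampheylborinate ester 21 (not isolated)
Conditions: B-allyldiisopinocampheylborane of the (−)-α-pinene series (salt-free, 1.5 equiv), Et2O, −100 → −78 °C; then MeOH, pH 7 phosphate buffer, 30% H2O2, 0 °C → rt
Reagents that add atoms: B-allyldiisopinocampheylborane [(−)-α-pinene series], C=CCB([C@H]1C[C@H]2C[C@@H]([C@@H]1C)C2(C)C)[C@H]1C[C@H]2C[C@@H]([C@@H]1C)C2(C)C
Why: Brown allylboration through a closed chair transition state, in which this reagent enantiomer delivers allyl to the Re face of the pivaldehyde-like aldehyde and gives the (4R) carbinol under reagent control (dr ≥ 10:1 expected, minor isomer removed by chromatography).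

Step 10
Reactants: 22; 9
Product: 23 (4R,6S,7E)-5,5,7-trimethyl-6-{[(2-oxo-2H-chromen-7-yl)oxy]methyl}nona-1,7-dien-4-yl (2R)-2-methylbutanoate
Conditions: pyridine, DMAP (20 mol %), CH2Cl2, 0 °C → rt
Reagents that add atoms: none
Why: DMAP-catalysed acylation of the hindered secondary alcohol by the acid chloride, with pyridine too weak a base to form the ketene, so neither the carbinol nor the acyl α-centre is disturbed.

Step 11
Reactants: 23
Product: 24 (1R,5S)-4,6,6-trimethyl-5-{[(2-oxo-2H-chromen-7-yl)oxy]methyl}cyclohex-3-en-1-yl (2R)-2-methylbutanoate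
Conditions: second-generation Hoveyda–Grubbs catalyst RuCl2(H2IMes)(=CH-C6H4-2-O-i-Pr) (5–10 mol %), 1,4-benzoquinone (10 mol %), toluene (5 mM), 80 °C, N2 sparge
Reagents that add atoms: none
Why: Ring-closing metathesis, in which the ruthenium carbene loads on the terminal allyl group and closes the six-membered ring onto the ethylidene olefin (helped by the gem-dimethyl group) with loss of propene, while both stereocentres and the electron-poor coumarin double bond stay untouched.

**Compound list**

1 | (4R)-4-benzyl-1,3-oxazolidin-2-one | O=C1N[C@H](Cc2ccccc2)CO1 | starting material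
2 | butanoyl chloride | CCCC(Cl)=O | starting material
3 | lithium (4R)-4-benzyl-2-oxo-1,3-oxazolidin-3-ide | [Li+].O=C1[N-][C@H](Cc2ccccc2)CO1 | intermediate (not isolated)
4 | (4R)-4-benzyl-3-butanoyl-1,3-oxazolidin-2-one | CCCC(=O)N1[C@H](Cc2ccccc2)COC1=O | intermediate
5 | sodium (1Z)-1-[(4R)-4-benzyl-2-oxo-1,3-oxazolidin-3-yl]but-1-en-1-olate | [Na+].CC/C=C(\[O-])N1[C@H](Cc2ccccc2)COC1=O | intermediate (not isolated)
6 | (4R)-4-benzyl-3-[(2R)-2-methylbutanoyl]-1,3-oxazolidin-2-one | CC[C@@H](C)C(=O)N1[C@H](Cc2ccccc2)COC1=O | intermediate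
7 | lithium (2R)-2-methylbutaneperoxoate | [Li+].CC[C@@H](C)C(=O)O[O-] | intermediate (not isolated)
8 | (2R)-2-methylbutanoic acid | CC[C@@H](C)C(=O)O | intermediate
9 | (2R)-2-methylbutanoyl chloride | CC[C@@H](C)C(=O)Cl | intermediate
10 | (2R)-but-3-yn-2-ol | C[C@@H](O)C#C | starting material
11 | 3-chloro-2-methylprop-1-ene | CC(=C)CCl | starting material
12 | sodium (2R)-but-3-yn-2-olate | [Na+].C[C@@H]([O-])C#C | intermediate (not isolated)
13 | (3R)-3-[(2-methylprop-2-en-1-yl)oxy]but-1-yne | C[C@@H](OCC(C)=C)C#C | intermediate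
14 | dimethyl{(1E,3R)-2-methyl-3-[(2-methylprop-2-en-1-yl)oxy]but-1-en-1-yl}alumane | C[C@@H](OCC(C)=C)/C(C)=C/[Al](C)C | intermediate (not isolated)
15 | lithium butyl(dimethyl){(1E,3R)-2-methyl-3-[(2-methylprop-2-en-1-yl)oxy]but-1-en-1-yl}aluminate | [Li+].C[C@@H](OCC(C)=C)/C(C)=C/[Al-](C)(C)CCCC | intermediate (not isolated)
16 | (2E,4R)-3-methyl-4-[(2-methylprop-2-en-1-yl)oxy]pent-2-en-1-ol | C[C@@H](OCC(C)=C)/C(C)=C/CO | intermediate
17 | 7-hydroxy-2H-chromen-2-one (umbelliferone) | Oc1ccc2ccc(=O)oc2c1 | starting material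
18 | 7-{[(2E,4R)-3-methyl-4-[(2-methylprop-2-en-1-yl)oxy]pent-2-en-1-yl]oxy}-2H-chromen-2-one | C[C@@H](OCC(C)=C)/C(C)=C/COc1ccc2ccc(=O)oc2c1 | intermediate
19 | 7-{[(2E,4R)-3-methyl-4-[(2-methylprop-1-en-1-yl)oxy]pent-2-en-1-yl]oxy}-2H-chromen-2-one | C[C@@H](OC=C(C)C)/C(C)=C/COc1ccc2ccc(=O)oc2c1 | intermediate (not isolated)
20 | (3S,4E)-2,2,4-trimethyl-3-{[(2-oxo-2H-chromen-7-yl)oxy]methyl}hex-4-enal | O=CC(C)(C)[C@@H](COc1ccc2ccc(=O)oc2c1)/C(C)=C/C | intermediate
21 | (4R,6S,7E)-5,5,7-trimethyl-6-{[(2-oxo-2H-chromen-7-yl)oxy]methyl}nona-1,7-dien-4-yl diisopinocampheylborinate [(−)-α-pinene series] | C=CC[C@@H](OB([C@H]1C[C@H]2C[C@@H]([C@@H]1C)C2(C)C)[C@H]1C[C@H]2C[C@@H]([C@@H]1C)C2(C)C)C(C)(C)[C@@H](COc1ccc2ccc(=O)oc2c1)/C(C)=C/C | intermediate (not isolated)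
22 | (4R,6S,7E)-5,5,7-trimethyl-6-{[(2-oxo-2H-chromen-7-yl)oxy]methyl}nona-1,7-dien-4-ol | C=CC[C@@H](O)C(C)(C)[C@@H](COc1ccc2ccc(=O)oc2c1)/C(C)=C/C | intermediate
23 | (4R,6S,7E)-5,5,7-trimethyl-6-{[(2-oxo-2H-chromen-7-yl)oxy]methyl}nona-1,7-dien-4-yl (2R)-2-methylbutanoate | CC[C@@H](C)C(=O)O[C@H](CC=C)C(C)(C)[C@@H](COc1ccc2ccc(=O)oc2c1)/C(C)=C/C | intermediate
24 | (1R,5S)-4,6,6-trimethyl-5-{[(2-oxo-2H-chromen-7-yl)oxy]methyl}cyclohex-3-en-1-yl (2R)-2-methylbutanoate | CC[C@@H](C)C(=O)O[C@@H]1CC=C(C)[C@H](COc2ccc3ccc(=O)oc3c2)C1(C)C | target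

**Step count and risks**

Total step count: 11. Longest linear sequence: 7 (steps 5–11, from 10 to 24). The acid chloride branch (steps 1–4) enters at step 10, and umbelliferone 17 enters at step 7.

Steps most likely to fail:

Step 8 (isomerisation–Claisen). The 1,1-disubstituted methallyl olefin isomerises more slowly than a plain allyl ether, the coumarin may bind the cationic iridium, and the rearrangement has to build a quaternary carbon. Fallback: set out from 10 and make the enol ether by C–O cross-coupling instead of olefin isomerisation. Methylalumination/hydroxymethylation of the free alkynol (Me3Al 3 equiv, Cp2ZrCl2; n-BuLi; (CH2O)n) gives (2R,3E)-3-methylpent-3-ene-2,5-diol F1. Mitsunobu reaction with one equivalent of 17 (PPh3, DIAD, THF, 0 °C) etherifies the primary allylic hydroxyl preferentially and gives 7-{[(2E,4R)-4-hydroxy-3-methylpent-2-en-1-yl]oxy}-2H-chromen-2-one F2. Copper-catalysed coupling of F2 with 1-iodo-2-methylprop-1-ene (CuI, 3,4,7,8-tetramethyl-1,10-phenanthroline, Cs2CO3, o-xylene, 120 °C) forms enol ether 19, which rearranges in the same pot, and the route is rejoined at 20.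

Step 11 (ring-closing metathesis). The ring has to close onto a trisubstituted ethylidene olefin that is flanked by a tertiary and a quaternary carbon, so cyclisation may stall at the loaded carbene or give dimers. Fallback: set out from 23 and exchange the ethylidene partner for an isopropenyl group before the metathesis. Chemoselective epoxidation of the electron-rich trisubstituted olefin (mCPBA, NaHCO3, CH2Cl2, 0 °C) gives (4R,6S)-6-(2,3-dimethyloxiran-2-yl)-5,5-dimethyl-7-[(2-oxo-2H-chromen-7-yl)oxy]hept-1-en-4-yl (2R)-2-methylbutanoate F3 as a mixture of oxirane diastereomers. Periodic acid cleavage (H5IO6, THF–H2O, 0 °C) gives (3S,5R)-4,4-dimethyl-2-oxo-3-{[(2-oxo-2H-chromen-7-yl)oxy]methyl}oct-7-en-5-yl (2R)-2-methylbutanoate F4. Non-basic Lombardo methylenation (Zn, CH2Br2, TiCl4, THF–CH2Cl2, 0 °C; chosen because F4 is a β-aryloxy ketone that would eliminate with a basic ylide) gives (4R,6S)-5,5,7-trimethyl-6-{[(2-oxo-2H-chromen-7-yl)oxy]methyl}octa-1,7-dien-4-yl (2R)-2-methylbutanoate F5. Its terminal and 1,1-disubstituted olefins close readily with the second-generation Grubbs catalyst RuCl2(=CHPh)(H2IMes)(PCy3) in CH2Cl2 at 40 °C, and the route is rejoined at 24.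

Step 6 (methylalumination with formaldehyde trapping). The one-pot capture of the alkenylaluminate by paraformaldehyde is capricious, and n-BuLi could instead deprotonate the bis-allylic ether if aluminate formation is incomplete. Fallback: set out from 13 and install the CH2OH carbon through an isolable vinyl iodide. The same methylalumination is quenched with I2 (THF, −30 °C) to give (1E,3R)-1-iodo-2-methyl-3-[(2-methylprop-2-en-1-yl)oxy]but-1-ene F6. Lithium–iodine exchange (t-BuLi 2 equiv, Et2O, −78 °C) and formylation with DMF give (2E,4R)-3-methyl-4-[(2-methylprop-2-en-1-yl)oxy]pent-2-enal F7. Luche reduction (NaBH4, CeCl3·7H2O, MeOH, 0 °C) rejoins the route at 16.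

**Further compounds**

F1 | step 8 | (2R,3E)-3-methylpent-3-ene-2,5-diol | C[C@@H](O)/C(C)=C/CO
F2 | step 8 | 7-{[(2E,4R)-4-hydroxy-3-methylpent-2-en-1-yl]oxy}-2H-chromen-2-one | C[C@@H](O)/C(C)=C/COc1ccc2ccc(=O)oc2c1
F3 | step 11 | (4R,6S)-6-(2,3-dimethyloxiran-2-yl)-5,5-dimethyl-7-[(2-oxo-2H-chromen-7-yl)oxy]hept-1-en-4-yl (2R)-2-methylbutanoate, oxirane diastereomers | CC[C@@H](C)C(=O)O[C@H](CC=C)C(C)(C)[C@@H](COc1ccc2ccc(=O)oc2c1)C1(C)OC1C
F4 | step 11 | (3S,5R)-4,4-dimethyl-2-oxo-3-{[(2-oxo-2H-chromen-7-yl)oxy]methyl}oct-7-en-5-yl (2R)-2-methylbutanoate | CC[C@@H](C)C(=O)O[C@H](CC=C)C(C)(C)[C@@H](COc1ccc2ccc(=O)oc2c1)C(C)=O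
F5 | step 11 | (4R,6S)-5,5,7-trimethyl-6-{[(2-oxo-2H-chromen-7-yl)oxy]methyl}octa-1,7-dien-4-yl (2R)-2-methylbutanoate | CC[C@@H](C)C(=O)O[C@H](CC=C)C(C)(C)[C@@H](COc1ccc2ccc(=O)oc2c1)C(C)=C
F6 | step 6 | (1E,3R)-1-iodo-2-methyl-3-[(2-methylprop-2-en-1-yl)oxy]but-1-ene | C[C@@H](OCC(C)=C)/C(C)=C/I
F7 | step 6 | (2E,4R)-3-methyl-4-[(2-methylprop-2-en-1-yl)oxy]pent-2-enal | C[C@@H](OCC(C)=C)/C(C)=C/C=O
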